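## Structural features

The target is a 2-arylchroman-4-one (flavanone): benzo ring A is fused to the oxygen heterocycle ring C through C4a and C8a, and ring B hangs from C2. Ring A is substituted everywhere except C5, with 3-methylbut-2-enyl (prenyl) groups at C6 and C8 on either side of the C7 hydroxyl; ring B carries a 4'-hydroxyl with a third prenyl group beside it at C3'. C2 is the only stereocentre, (S), and has no stereogenic neighbour, so its configuration must come from a reagent or catalyst. It is fragile: O1 is the beta leaving group of the C4 ketone, so base or strong acid can open ring C to the 2'-hydroxychalcone and re-close it as the racemate, more easily once the 4'-hydroxyl is free. The three trisubstituted alkenes are the other weak points: each sits ortho to a phenol and can cyclise to a 2,2-dimethylchroman in acid, and each is a trap for electrophilic carbenes, oxidants and hydrogenation. The real difficulty is to set one isolated, epimerisable benzylic ether centre with absolute control while placing three prenyl groups, one at the crowded C8 between O1 and O7. The key step exploits the C2–H bond, which is flanked by O1 and the electron-rich ring B: in a benzyl ether of ring A this doubly activated methylene lies within reach of a carbene at C3 through a six-membered transition state, so C2–C3, ring C and the stereocentre arise in one catalytic event.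

## Logic of the disconnections

13 to 12: the two phenolic O–CH2 bonds at O7 and O4' are cut. Free phenols would undergo O–H insertion with the carbenoid, slow the cross-coupling, and as phenoxides promote ring opening at C2. Both are therefore carried as methoxymethyl acetals, which tolerate base, enolate chemistry, the carbenoid and palladium. The forward step must be an acid unmasking mild enough to spare three ortho-prenylphenol units and the C2 centre.

12 to 10 and 11: the three aryl–CH2 bonds at C6, C8 and C3' are cut. No prenyl alkene can be present when the carbene is generated, so each is replaced by bromine, an inert placeholder that electrophilic bromination puts at exactly the right positions. All three side chains then come from one reagent in one operation. The forward step must couple three times, including at C8 between two oxygens, transfer the allyl group at its CH2 terminus, and run without base so that C2 is not opened.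

10 to 9: the C2–C3 bond is cut, opening ring C to an aryl diazomethyl ketone whose ortho oxygen carries the ring-B benzyl group. This single cut removes the ring, the only stereocentre and the only C–C bond between the two halves of ring C. The forward step must choose one of two enantiotopic benzylic hydrogens and must prefer C–H insertion to attack on the ether oxygen.

9 to 7 (through 8): the C=N2 bond at the future C3 is cut back to a methyl ketone. Diazo transfer to an activated ketone avoids an acid chloride, whose HCl would threaten two acetals and an acid-labile 4-alkoxybenzyl ether, and avoids diazomethane-type reagents. The ketone has one enolisable position, so the only demands are clean C-acylation of its enolate and careful handling of a sulfonyl azide.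

7 to 3 and 6: the O–CH2 bond that becomes O1–C2 is cut. It is the convergent junction of the ring-A and ring-B halves. The forward step must O-alkylate a hindered, hydrogen-bonded but acidic phenol under conditions that spare the acetals, which points to a redox condensation of the benzylic alcohol over an unstable 4-alkoxybenzyl halide.

3 to 2 to 1: the O7 acetal bond and the two C–Br bonds are cut. Positions 3 and 5 of the resorcinol ketone, each ortho or para to both hydroxyls, are the future C8 and C6, and the ketone-chelated hydroxyl is the future O1. The forward steps must stop at the ring dibromide without touching the acetyl group and must protect only the non-chelated hydroxyl.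

6 to 5 to 4: the benzylic C–H bond (reduction) and the O4' acetal bond are cut, leading to a purchasable bromophenol aldehyde that already has the 3'-bromine in place. Both forward steps are routine.

## Other disconnections considered

Alternative 1: The cut removes C3–C4 and O1–C2 together, dividing ring C between a ring-A salicylaldehyde, 4-(tert-butyldimethylsilyloxy)-2-hydroxy-3,5-diprenylbenzaldehyde A2, and a ring-B styrene, tert-butyldimethyl(2-prenyl-4-vinylphenoxy)silane A3.
- Forward step: under a chiral phosphoric acid and a methyl orthoester, A2 would form a C4-methoxy ortho-quinone methide that adds A3 in an inverse-demand [4+2] to give the 2,4-cis flavan A1.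
- In its favour: it is convergent, makes two ring bonds at once, carries all three prenyl groups from the start, and needs neither tin nor a diazo compound. On these four points it is the better plan.
- Against it here:
  - A1 is at the wrong oxidation level. The C4 methyl ether must be converted to the ketone in the presence of three alkenes and two electron-rich rings, and the C4 centre is made only to be destroyed.
  - The Brønsted acid meets, in A2, a free phenol ortho to the C8 prenyl group, the arrangement that cyclises to a dimethylchroman.
  - A2 needs a regiocontrolled double prenylation of a resorcinol aldehyde.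
  - Facial control has to be imposed on a cationic heterodiene with no hydrogen-bond donor left for the catalyst.
- Comparison: on stereocontrol the two plans are equal in kind, one catalyst-controlled event fixing C2 with comparable uncertainty. On compatibility of the prenyl groups with the key step and on redox economy the chosen plan is better. Counting the routes to A2 and A3 and the C4 adjustment, it is unlikely to be shorter than the nine steps chosen.

Alternative 2: The cut is O1–C8a. The precursor is the open-chain (S)-benzylic alcohol with a C8a bromide and a ketal-masked C4 ketone, (S)-2-{2-[2-bromo-4-(methoxymethoxy)-3,5-diprenylphenyl]-1,3-dioxolan-2-yl}-1-[4-(methoxymethoxy)-3-prenylphenyl]ethanol A5.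
- Forward step: intramolecular palladium-catalysed aryl ether formation (Buchwald–Hartwig type) would close ring C to the ketal A4.
- In its favour: no bond at the stereocentre is broken, so the configuration of A5 is carried into A4 by mechanism. This is better than relying on discrimination of enantiotopic hydrogens. Alkenes are tolerated by zerovalent palladium, so the prenyl groups can be in place.
- Against it here:
  - A secondary benzylic alkoxide on palladium is prone to beta-hydride elimination, giving ketone and reduced arene.
  - The C8a bromide is flanked by the C8 prenyl group and the quaternary ketal carbon, so both oxidative addition and C–O reductive elimination are hindered.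
  - Strong base and heat are needed.
  - A5 requires a pentasubstituted bromoarene of defined pattern, a separate asymmetric step to set the carbinol, and ketal installation and removal.
- Comparison: the final acid step (ketal plus acetals) carries the same risk to the prenyl groups as the chosen plan, so the two are equal there. On security of configuration Alternative 2 is better. On accessibility of the precursor, on the steric demand of the ring closure and on step count the chosen plan is better.

Alternative 3: The cuts are C4a–C5 and C8a–C8, so ring A is built last.
- Forward step: the silyloxydiene 3-(tert-butyldimethylsilyloxy)-7-methyl-2-(3-methylbut-2-enyl)octa-1,3,6-triene A8 would add across the enone double bond of (S)-5-iodo-2-[4-(methoxymethoxy)-3-prenylphenyl]-2,3-dihydro-4H-pyran-4-one A7. Loss of HI and dehydrogenation with a high-potential quinone would then give the flavanone A6.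
- In its favour: the substitution pattern of ring A is written into the diene, so there is no arene regiochemistry to control, and no cross-coupling at crowded C8. On this point it is the better plan. The C2 centre of A7 could come from a well-established catalytic asymmetric hetero-Diels–Alder reaction, which is at least equal in reliability to the carbenoid step.
- Against it here:
  - A7 is a vinylogous ester and a poor dienophile, so heat or a Lewis acid is needed. Either can ionise the C2–O1 bond next to the electron-rich ring B.
  - A8 is a crowded, geometry-dependent diene that is not simple to make as one isomer.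
  - The aromatisation exposes three prenyl groups and a silyl enol ether to an oxidising quinone and to liberated HI.
- Comparison: both plans end with phenol deprotection and are equal there. On mechanism the chosen plan has one delicate selectivity (insertion against ylide), whereas Alternative 3 has several (cycloaddition rate, regiochemistry, oxidation chemoselectivity). The routes to A7 and A8 make it longer.

Key step: step 7

Remark on the chemistry: The enantiomer of Rh2(PTTL)4 is chosen to deliver the (S) centre. Either form of this catalyst can be made from the corresponding tert-leucine.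

Abbreviations: prenyl = 3-methylbut-2-enyl; MOM = methoxymethyl; flavanone = 2-phenylchroman-4-one with the usual numbering.

## Route

Step 1
Reactants: 1 2,4-dihydroxyacetophenone
Product: 2 1-(3,5-dibromo-2,4-dihydroxyphenyl)ethanone
Conditions: NBS (2.1 equiv), MeCN, 0 °C to rt
Reagents that add atoms: N-bromosuccinimide, O=C1CCC(=O)N1Br
Why: Electrophilic aromatic bromination; C3 and C5 are each ortho or para to both hydroxyls and C6 is not, so two equivalents should stop at the 3,5-dibromide, and without strong acid the acetyl group is not enolised and brominated.

Step 2
Reactants: 2 1-(3,5-dibromo-2,4-dihydroxyphenyl)ethanone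
Product: 3 1-[3,5-dibromo-2-hydroxy-4-(methoxymethoxy)phenyl]ethanone
Conditions: MOMCl (1.1 equiv), i-Pr2NEt (1.2 equiv), CH2Cl2, 0 °C
Reagents that add atoms: chloromethyl methyl ether, COCCl
Why: O-alkylation to the mixed acetal; the C2 hydroxyl is held in a hydrogen bond to the acetyl carbonyl, and the C4 hydroxyl (two ortho bromines, para acyl) is the more acidic, so one equivalent of base and electrophile should go to O4.

Step 3
Reactants: 4 3-bromo-4-hydroxybenzaldehyde
Product: 5 3-bromo-4-(methoxymethoxy)benzaldehyde
Conditions: MOMCl, i-Pr2NEt, CH2Cl2, 0 °C to rt
Reagents that add atoms: chloromethyl methyl ether, COCCl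
Why: Standard methoxymethylation of a phenol; the only acidic site is the phenol and the aldehyde is inert to the amine base.

Step 4
Reactants: 5 3-bromo-4-(methoxymethoxy)benzaldehyde
Product: 6 [3-bromo-4-(methoxymethoxy)phenyl]methanol
Conditions: NaBH4, MeOH, 0 °C
Reagents that add atoms: none
Why: Borohydride reduction of an aromatic aldehyde; the aryl bromide and the acetal do not react.

Step 5
Reactants: 3 1-[3,5-dibromo-2-hydroxy-4-(methoxymethoxy)phenyl]ethanone; 6 [3-bromo-4-(methoxymethoxy)phenyl]methanol
Product: 7 1-{3,5-dibromo-2-[3-bromo-4-(methoxymethoxy)benzyloxy]-4-(methoxymethoxy)phenyl}ethanone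
Conditions: PPh3, DIAD, THF, 0 °C to rt
Reagents that add atoms: none
Why: Mitsunobu etherification; the acidic ortho-acyl, ortho-bromo phenol protonates the betaine and its phenoxide displaces the primary benzylic alkoxyphosphonium, under neutral conditions that spare both acetals and avoid an unstable 4-alkoxybenzyl halide.

Step 6
Reactants: 7 1-{3,5-dibromo-2-[3-bromo-4-(methoxymethoxy)benzyloxy]-4-(methoxymethoxy)phenyl}ethanone
Product: 9 2-diazo-1-{3,5-dibromo-2-[3-bromo-4-(methoxymethoxy)benzyloxy]-4-(methoxymethoxy)phenyl}ethanone, via trifluoroacetyl diketone 8 (not isolated)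
Conditions: LiN(SiMe3)2, THF, –78 °C; CF3CO2CH2CF3; cold 0.5 M HCl work-up; then 4-AcNHC6H4SO2N3, Et3N, H2O (1 equiv), MeCN, rt
Reagents that add atoms: 4-acetamidobenzenesulfonyl azide, CC(=O)Nc1ccc(cc1)S(=O)(=O)N=[N+]=[N-] (the two diazo nitrogens of 9); 2,2,2-trifluoroethyl trifluoroacetate, O=C(OCC(F)(F)F)C(F)(F)F (the trifluoroacetyl group of 8 only)
Why: Detrifluoroacetylative diazo transfer (Regitz-type); the lithium enolate of the methyl ketone is C-acylated to diketone 8, whose activated methylene takes the diazo group from the sulfonyl azide with loss of the trifluoroacetyl group as the N-acylsulfonamide, so no acid chloride, HCl or diazomethane-type reagent is involved.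

Step 7
Reactants: 9 2-diazo-1-{3,5-dibromo-2-[3-bromo-4-(methoxymethoxy)benzyloxy]-4-(methoxymethoxy)phenyl}ethanone
Product: 10 (S)-6,8,3'-tribromo-7,4'-bis(methoxymethoxy)flavanone
Conditions: Rh2(PTTL)4 (1 mol %, whichever enantiomer gives 10), CH2Cl2, 4 Å MS, 0 °C, slow addition of 9
Reagents that add atoms: none
Why: Rh2(PTTL)4, dirhodium tetrakis(N-phthaloyl-tert-leucinate), binds the diazo carbon of 9 at an axial site of the divalent rhodium dimer and N2 leaves, giving an electrophilic acyl carbenoid at C3. The carbenoid carbon engages one hydrogen of the O1–CH2 group in a concerted, asynchronous three-centre C–H insertion with hydride-like transfer, the developing positive charge at C2 being carried by O1 and by the 4'-oxygenated ring B; C2–C3 forms and the catalyst is released. The closest known reaction type is the chiral dirhodium-carboxylate-catalysed intramolecular C–H insertion of ortho-alkoxyaryl diazoketones to chroman-4-ones, benzyl ethers included. Ring C closes by 1,6-insertion through a six-membered transition state (C3, C4, C4a, C8a, O1, C2) as a C–C ring closure; a five-membered insertion is not possible because that position is the ether oxygen. The C2 centre is under catalyst control: the chiral pocket of the four N-phthaloyl-tert-leucinate ligands distinguishes the two enantiotopic hydrogens of the prochiral methylene, and the (S) product is the planned outcome. The step needs chemoselectivity for insertion over attack on the O1 lone pair (oxonium ylide, then 1,2-benzyl shift to a 2-benzylbenzofuran-3-one) and over carbene dimerisation. O1 is made a poor donor by the ortho acyl group and the C8 bromine on an electron-poor ring, the benzylic C–H is made hydridic by the para acetal oxygen, bromine in place of every prenyl group removes cyclopropanation, and slow addition keeps the diazoketone concentration low. The new centre is not alpha to the ketone and the medium is neutral and aprotic, so it should not erode.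

Step 8
Reactants: 10 (S)-6,8,3'-tribromo-7,4'-bis(methoxymethoxy)flavanone; 11 tributyl(3-methylbut-2-enyl)stannane
Product: 12 (S)-7,4'-bis(methoxymethoxy)-6,8,3'-triprenylflavanone
Conditions: Pd(PPh3)4 (10 mol %), 11 (4.5 equiv), DMF, 95 °C, degassed, dark
Reagents that add atoms: none
Why: Threefold Stille cross-coupling; zerovalent palladium inserts into each C–Br bond, the allylic stannane transmetallates at its CH2 terminus and reductive elimination gives the linear prenyl arene, under neutral, base-free conditions that should leave the base-labile C2 centre and the acetals untouched.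

Step 9
Reactants: 12 (S)-7,4'-bis(methoxymethoxy)-6,8,3'-triprenylflavanone
Product: 13 (2S)-7-hydroxy-2-[4-hydroxy-3-(3-methylbut-2-enyl)phenyl]-6,8-bis(3-methylbut-2-enyl)chroman-4-one (the target)
Conditions: 3 M aq. HCl, MeOH, 40 °C, stopped at full conversion
Reagents that add atoms: none
Why: Acid-catalysed acetal exchange of the two aryl methoxymethyl ethers with methanol; aryl acetals cleave under conditions mild enough that hydroalkoxylation of the prenyl groups and acid-mediated opening of ring C should remain slow.

## Compound list

1 | 2,4-dihydroxyacetophenone | CC(=O)c1ccc(O)cc1O | starting material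
2 | 1-(3,5-dibromo-2,4-dihydroxyphenyl)ethanone | CC(=O)c1cc(Br)c(O)c(Br)c1O | intermediate
3 | 1-[3,5-dibromo-2-hydroxy-4-(methoxymethoxy)phenyl]ethanone | CC(=O)c1cc(Br)c(OCOC)c(Br)c1O | intermediate
4 | 3-bromo-4-hydroxybenzaldehyde | O=Cc1ccc(O)c(Br)c1 | starting material
5 | 3-bromo-4-(methoxymethoxy)benzaldehyde | COCOc1ccc(C=O)cc1Br | intermediate
6 | [3-bromo-4-(methoxymethoxy)phenyl]methanol | COCOc1ccc(CO)cc1Br | intermediate
7 | 1-{3,5-dibromo-2-[3-bromo-4-(methoxymethoxy)benzyloxy]-4-(methoxymethoxy)phenyl}ethanone | CC(=O)c1cc(Br)c(OCOC)c(Br)c1OCc1ccc(OCOC)c(Br)c1 | intermediate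
8 | 1-{3,5-dibromo-2-[3-bromo-4-(methoxymethoxy)benzyloxy]-4-(methoxymethoxy)phenyl}-4,4,4-trifluorobutane-1,3-dione | O=C(CC(=O)C(F)(F)F)c1cc(Br)c(OCOC)c(Br)c1OCc1ccc(OCOC)c(Br)c1 | intermediate (not isolated)
9 | 2-diazo-1-{3,5-dibromo-2-[3-bromo-4-(methoxymethoxy)benzyloxy]-4-(methoxymethoxy)phenyl}ethanone | [N-]=[N+]=CC(=O)c1cc(Br)c(OCOC)c(Br)c1OCc1ccc(OCOC)c(Br)c1 | intermediate
10 | (S)-6,8,3'-tribromo-7,4'-bis(methoxymethoxy)flavanone | COCOc1ccc([C@@H]2CC(=O)c3cc(Br)c(OCOC)c(Br)c3O2)cc1Br | intermediate
11 | tributyl(3-methylbut-2-enyl)stannane | CCCC[Sn](CCCC)(CCCC)CC=C(C)C | starting material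
12 | (S)-7,4'-bis(methoxymethoxy)-6,8,3'-triprenylflavanone | COCOc1ccc([C@@H]2CC(=O)c3cc(CC=C(C)C)c(OCOC)c(CC=C(C)C)c3O2)cc1CC=C(C)C | intermediate
13 | (2S)-7-hydroxy-2-[4-hydroxy-3-(3-methylbut-2-enyl)phenyl]-6,8-bis(3-methylbut-2-enyl)chroman-4-one | CC(C)=CCc1cc([C@@H]2CC(=O)c3cc(CC=C(C)C)c(O)c(CC=C(C)C)c3O2)ccc1O | target

## Step count and risks

Total: 9 steps. Longest linear sequence: 7 steps (1 to 2 to 3 to 7 to 9 to 10 to 12 to 13; the branch from 4 is equally long).

**Step 7 (key step).** The most likely failure is diversion of the acceptor-only carbenoid to the ether oxygen, followed by benzyl migration, or insufficient discrimination between the two enantiotopic hydrogens. A diazomethyl ketone gives the least stabilised and least selective carbenoid of its class. Fallback, leaving the carbenoid approach: from 3 and 5, Claisen–Schmidt condensation (KOH, EtOH, rt) should give the chalcone (E)-1-[3,5-dibromo-2-hydroxy-4-(methoxymethoxy)phenyl]-3-[3-bromo-4-(methoxymethoxy)phenyl]prop-2-en-1-one F1. Intramolecular oxa-Michael addition (NaOAc, EtOH, reflux) should close it to racemic 6,8,3'-tribromo-7,4'-bis(methoxymethoxy)flavanone F2. Kinetic resolution by asymmetric transfer hydrogenation with RuCl(p-cymene)[(R,R)-TsDPEN] in HCO2H/Et3N, stopped near half conversion, should reduce the (R)-ketone to the cis alcohol (2R,4R)-6,8,3'-tribromo-7,4'-bis(methoxymethoxy)flavan-4-ol F3 and leave the (S)-ketone. The catalyst enantiomer is the one that consumes the (R)-ketone, expected by analogy with the parent flavanone to be the (R,R) form. The route is rejoined at 10, at the cost of at most half the material.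

**Step 8.** Three things may go wrong: incomplete coupling at the C8 bromide between two oxygens, transfer of the allyl group through its substituted terminus (giving a 1,1-dimethylallyl group), and slow thermal erosion at C2 during a long reaction at 95 °C. Fallback: from 10, threefold Stille coupling with allyltributylstannane (Pd(PPh3)4, toluene, 90 °C) should give (S)-6,8,3'-triallyl-7,4'-bis(methoxymethoxy)flavanone F4. The unsubstituted allyl group transmetallates faster and has no regiochemical ambiguity. Threefold cross-metathesis with 2-methylbut-2-ene as solvent (second-generation Grubbs catalyst, RuCl2(=CHPh)(PCy3)(H2IMes), rt) should then convert each allyl into a prenyl group, rejoining the route at 12.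

**Step 9.** The risk is acid-promoted cyclisation of a prenyl group onto its neighbouring phenol as soon as that phenol is set free, or loss of configuration through acid-mediated opening of ring C. Fallback, moving the acid step to a stage without alkenes: from 10, 3 M HCl in MeOH should give (S)-6,8,3'-tribromo-7,4'-dihydroxyflavanone F5. Silylation (t-BuMe2SiOTf, 2,6-lutidine, CH2Cl2, 0 °C) should give (S)-6,8,3'-tribromo-7,4'-bis(tert-butyldimethylsilyloxy)flavanone F6. Stille coupling with 11 (Pd(PPh3)4, toluene, 100 °C) should give (S)-7,4'-bis(tert-butyldimethylsilyloxy)-6,8,3'-triprenylflavanone F7. Fluoride buffered with acetic acid (Bu4NF, AcOH, THF, 0 °C) then removes both silyl groups without strong acid or free base, arriving at 13.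

**Step 5.** The phenol lies between a bromine and the acetyl group, so its phenoxide may attack the alkoxyphosphonium too slowly and the activated benzylic alcohol may be consumed by the hydrazide instead. Fallback: from 6, Appel bromination (CBr4, PPh3, CH2Cl2, 0 °C) should give 3-bromo-4-(methoxymethoxy)benzyl bromide F8, used at once with 3 (K2CO3, DMF, rt) in a Williamson etherification that rejoins the route at 7.

**Step 2.** Site selectivity between the two acidic hydroxyls of the dibromide may be lost, with alkylation at O2 or at both oxygens. Fallback, reversing the order: from 1, methoxymethylation (MOMCl, K2CO3, acetone, rt) goes to the non-chelated hydroxyl and should give 1-[2-hydroxy-4-(methoxymethoxy)phenyl]ethanone F9. Dibromination with NBS (2.1 equiv, MeCN, rt), which generates no strong acid, should then give 3, where the route is rejoined.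

## Further compounds

F1 | step 7 | (E)-1-[3,5-dibromo-2-hydroxy-4-(methoxymethoxy)phenyl]-3-[3-bromo-4-(methoxymethoxy)phenyl]prop-2-en-1-one | COCOc1ccc(/C=C/C(=O)c2cc(Br)c(OCOC)c(Br)c2O)cc1Br
F2 | step 7 | racemic 6,8,3'-tribromo-7,4'-bis(methoxymethoxy)flavanone | COCOc1ccc(C2CC(=O)c3cc(Br)c(OCOC)c(Br)c3O2)cc1Br
F3 | step 7 | (2R,4R)-6,8,3'-tribromo-7,4'-bis(methoxymethoxy)flavan-4-ol | COCOc1ccc([C@H]2C[C@@H](O)c3cc(Br)c(OCOC)c(Br)c3O2)cc1Br
F4 | step 8 | (S)-6,8,3'-triallyl-7,4'-bis(methoxymethoxy)flavanone | COCOc1ccc([C@@H]2CC(=O)c3cc(CC=C)c(OCOC)c(CC=C)c3O2)cc1CC=C
F5 | step 9 | (S)-6,8,3'-tribromo-7,4'-dihydroxyflavanone | Oc1ccc([C@@H]2CC(=O)c3cc(Br)c(O)c(Br)c3O2)cc1Br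
F6 | step 9 | (S)-6,8,3'-tribromo-7,4'-bis(tert-butyldimethylsilyloxy)flavanone | CC(C)(C)[Si](C)(C)Oc1ccc([C@@H]2CC(=O)c3cc(Br)c(O[Si](C)(C)C(C)(C)C)c(Br)c3O2)cc1Br
F7 | step 9 | (S)-7,4'-bis(tert-butyldimethylsilyloxy)-6,8,3'-triprenylflavanone | CC(C)=CCc1cc([C@@H]2CC(=O)c3cc(CC=C(C)C)c(O[Si](C)(C)C(C)(C)C)c(CC=C(C)C)c3O2)ccc1O[Si](C)(C)C(C)(C)C
F8 | step 5 | 3-bromo-4-(methoxymethoxy)benzyl bromide | COCOc1ccc(CBr)cc1Br
F9 | step 2 | 1-[2-hydroxy-4-(methoxymethoxy)phenyl]ethanone | CC(=O)c1ccc(OCOC)cc1O
A1 | alternative 1 | (2S,4S)-7,4'-bis(tert-butyldimethylsilyloxy)-4-methoxy-6,8,3'-triprenylflavan | CC(C)=CCc1cc([C@@H]2C[C@H](OC)c3cc(CC=C(C)C)c(O[Si](C)(C)C(C)(C)C)c(CC=C(C)C)c3O2)ccc1O[Si](C)(C)C(C)(C)C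
A2 | alternative 1 | 4-(tert-butyldimethylsilyloxy)-2-hydroxy-3,5-bis(3-methylbut-2-enyl)benzaldehyde | O=Cc1cc(CC=C(C)C)c(O[Si](C)(C)C(C)(C)C)c(CC=C(C)C)c1O
A3 | alternative 1 | tert-butyldimethyl[2-(3-methylbut-2-enyl)-4-vinylphenoxy]silane | C=Cc1ccc(O[Si](C)(C)C(C)(C)C)c(CC=C(C)C)c1
A4 | alternative 2 | (S)-7,4'-bis(methoxymethoxy)-6,8,3'-triprenylflavanone ethylene ketal | COCOc1ccc([C@@H]2CC3(OCCO3)c4cc(CC=C(C)C)c(OCOC)c(CC=C(C)C)c4O2)cc1CC=C(C)C
A5 | alternative 2 | (S)-2-{2-[2-bromo-4-(methoxymethoxy)-3,5-bis(3-methylbut-2-enyl)phenyl]-1,3-dioxolan-2-yl}-1-[4-(methoxymethoxy)-3-(3-methylbut-2-enyl)phenyl]ethanol | COCOc1ccc([C@@H](O)CC2(OCCO2)c2cc(CC=C(C)C)c(OCOC)c(CC=C(C)C)c2Br)cc1CC=C(C)C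
A6 | alternative 3 | (S)-7-(tert-butyldimethylsilyloxy)-4'-(methoxymethoxy)-6,8,3'-triprenylflavanone | CC(C)=CCc1cc([C@@H]2CC(=O)c3cc(CC=C(C)C)c(O[Si](C)(C)C(C)(C)C)c(CC=C(C)C)c3O2)ccc1OCOC
A7 | alternative 3 | (S)-5-iodo-2-[4-(methoxymethoxy)-3-(3-methylbut-2-enyl)phenyl]-2,3-dihydro-4H-pyran-4-one | COCOc1ccc([C@@H]2CC(=O)C(I)=CO2)cc1CC=C(C)C
A8 | alternative 3 | 3-(tert-butyldimethylsilyloxy)-7-methyl-2-(3-methylbut-2-enyl)octa-1,3,6-triene (enol ether geometry unspecified) | C=C(CC=C(C)C)C(O[Si](C)(C)C(C)(C)C)=CCC=C(C)C
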